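## Retrosynthetic overview

1. Target ⇒ silylene-locked spiro-alkene 21. The ring B halogens go on last (epoxide, trans-diaxial HBr opening, retentive OH→Cl through a bromonium ion), and C5–OH comes from hydroxyl-directed reduction of ketone 19.
2. Ring B (formed second) ⇒ ring-closing metathesis of an allyl arm and a methallyl-carbinol arm on C6 of ring-A diol 14.
3. Ring A (formed first), with quaternary C6, C7–O and C10–Br set in one step ⇒ stereospecific bromonium-initiated, carbonate-terminated cation–olefin cyclisation of the acyclic (Z)-allylic tert-butyl carbonate 10. This is the key step; no Diels–Alder and no enolate alkylation at C6 is used.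
4. 10 ⇒ prenol (enantioselective bromochlorination sets C10) + ethyl 2-allylacetoacetate (dianion alkylation, (E)-enol tosylate and Negishi methylation fix the alkene geometry).

Assumption: the antipode of the bromochlorination ligand that gives (R)-2 is used; locants C1–C11 are those of the target spiro[5.5]undecane (ring B = C1–C5, spiro carbon C6, ring A = C7–C11) and are applied to acyclic precursors by atom correspondence.

## Route

Step 1
Reactants: 1 3-methylbut-2-en-1-ol (prenol)
Product: 2 (2R)-2-bromo-3-chloro-3-methylbutan-1-ol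
Conditions: NBS, ClTi(OiPr)3, chiral tridentate Schiff-base diol ligand (20 mol %), hexanes, −20 °C
Reagents that add atoms: N-bromosuccinimide, O=C1CCC(=O)N1Br; chlorotitanium triisopropoxide, CC(C)O[Ti](Cl)(OC(C)C)OC(C)C
Why: Catalytic enantioselective bromochlorination of an allylic alcohol, in which the titanium-bound alkoxide is brominated on the face chosen by the ligand and chloride is delivered anti to the tertiary carbon (Markovnikov), fixing the future C10 as R.

Step 2
Reactants: 2 (2R)-2-bromo-3-chloro-3-methylbutan-1-ol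
Product: 3 (2R)-2-bromo-3-chloro-3-methylbutyl trifluoromethanesulfonate
Conditions: Tf2O, 2,6-lutidine, CH2Cl2, −78 °C
Reagents that add atoms: trifluoromethanesulfonic anhydride, O=S(=O)(OS(=O)(=O)C(F)(F)F)C(F)(F)F
Why: O-Sulfonylation (triflation) of the primary alcohol with a hindered base at low temperature gives an SN2-competent electrophile without touching the C–Br stereocentre.

Step 3
Reactants: 3 (2R)-2-bromo-3-chloro-3-methylbutyl trifluoromethanesulfonate; 4 ethyl 2-acetylpent-4-enoate (ethyl 2-allylacetoacetate)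
Product: 6 ethyl (6R)-6-bromo-7-chloro-7-methyl-3-oxo-2-(prop-2-en-1-yl)octanoate, via sodium lithium dianion 5 (not isolated)
Conditions: 4, NaH, THF, 0 °C; n-BuLi, 0 °C; then 3, −78 → −40 °C; H2O
Reagents that add atoms: none
Why: Weiler-type γ-alkylation of an acetoacetate dianion by a primary triflate (SN2) forms the C8–C9 bond faster than the base can attack the halides, and the C2 epimers of 6 converge in the next step.

Step 4
Reactants: 6 ethyl (6R)-6-bromo-7-chloro-7-methyl-3-oxo-2-(prop-2-en-1-yl)octanoate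
Product: 7 ethyl (2E,6R)-6-bromo-7-chloro-7-methyl-3-[(4-methylbenzenesulfonyl)oxy]-2-(prop-2-en-1-yl)oct-2-enoate
Conditions: TsCl, Et3N, N-methylimidazole (cat.), MeCN, −15 → 0 °C (lithium-free)
Reagents that add atoms: 4-toluenesulfonyl chloride, Cc1ccc(cc1)S(Cl)(=O)=O
Why: Stereocomplementary enol sulfonylation of a β-ketoester, in which the non-chelated ammonium enolate is O-tosylated with the sulfonate anti to the ester to give the (E)-enol tosylate (the Z isomer would need lithium chelation).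

Step 5
Reactants: 7 ethyl (2E,6R)-6-bromo-7-chloro-7-methyl-3-[(4-methylbenzenesulfonyl)oxy]-2-(prop-2-en-1-yl)oct-2-enoate
Product: 8 ethyl (2Z,6R)-6-bromo-7-chloro-3,7-dimethyl-2-(prop-2-en-1-yl)oct-2-enoate
Conditions: MeZnCl, Pd(dppf)Cl2 (5 mol %), THF, 50 °C
Reagents that add atoms: methylzinc chloride, C[Zn]Cl
Why: Negishi cross-coupling with retention of alkene geometry puts the methyl trans to the ester (ester cis to the bromochloro chain, Z), the ester-activated enol tosylate undergoing oxidative addition much faster than the unactivated alkyl halides.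

Step 6
Reactants: 8 ethyl (2Z,6R)-6-bromo-7-chloro-3,7-dimethyl-2-(prop-2-en-1-yl)oct-2-enoate
Product: 9 (2Z,6R)-6-bromo-7-chloro-3,7-dimethyl-2-(prop-2-en-1-yl)oct-2-en-1-ol
Conditions: i-Bu2AlH, CH2Cl2, −78 °C; aqueous work-up
Reagents that add atoms: none
Why: Hydride 1,2-reduction of the conjugated ester to the allylic alcohol at −78 °C leaves the alkyl bromide, the alkyl chloride and the alkene geometry untouched.

Step 7
Reactants: 9 (2Z,6R)-6-bromo-7-chloro-3,7-dimethyl-2-(prop-2-en-1-yl)oct-2-en-1-ol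
Product: 10 tert-butyl (2Z,6R)-6-bromo-7-chloro-3,7-dimethyl-2-(prop-2-en-1-yl)oct-2-en-1-yl carbonate
Conditions: Boc2O, DMAP (cat.), MeCN, 23 °C
Reagents that add atoms: di-tert-butyl dicarbonate, CC(C)(C)OC(=O)OC(=O)OC(C)(C)C
Why: DMAP-catalysed O-acylation (Boc protection) installs the internal carbonate nucleophile that will terminate the cyclisation.

Step 8
Reactants: 10 tert-butyl (2Z,6R)-6-bromo-7-chloro-3,7-dimethyl-2-(prop-2-en-1-yl)oct-2-en-1-yl carbonate
Product: 13 (4aR,6R,8aR)-6-bromo-5,5,8a-trimethyl-4a-(prop-2-en-1-yl)hexahydro-4H-1,3-benzodioxin-2-one, via bromonium chloride 11 (not isolated), via tert-butoxydioxanylium chloride 12 (not isolated)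
Conditions: HFIP (0.01 M), 2,6-di-tert-butyl-4-methylpyridine, 25 → 40 °C
Reagents that add atoms: none
Why: Proposed new method: in ionising, weakly nucleophilic HFIP the tertiary chloride leaves with anchimeric assistance from the anti bromine to give the enantiopure bromonium ion 11 (C10 retained as R), which is opened at its tertiary carbon by C6 of the (Z)-tetrasubstituted alkene through a chair transition state with equatorial bromine while the tert-butyl carbonate carbonyl captures the developing C7 cation anti (dioxanylium 12, then loss of isobutene), so that the alkene geometry fixes the quaternary C6 (CH2O arm axial, allyl equatorial) and the tether fixes C7 (oxygen equatorial, cis to the CH2O arm); the closest known reaction types are the stereospecific solvolytic bromopolyene cyclisation of enantioenriched vicinal bromochlorides and tert-butyl-carbonate-terminated bromonium cation–olefin cyclisations.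

Step 9
Reactants: 13 (4aR,6R,8aR)-6-bromo-5,5,8a-trimethyl-4a-(prop-2-en-1-yl)hexahydro-4H-1,3-benzodioxin-2-one
Product: 14 (1R,2R,4R)-4-bromo-2-(hydroxymethyl)-1,3,3-trimethyl-2-(prop-2-en-1-yl)cyclohexan-1-ol
Conditions: K2CO3 (cat.), MeOH, 0 → 23 °C
Reagents that add atoms: none
Why: Base-catalysed transesterification (methanolysis) of the cyclic carbonate frees the primary and tertiary hydroxyls, K2CO3 being too weak to ionise the tertiary alcohol toward displacement of the neopentyl-type bromide.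

Step 10
Reactants: 14 (1R,2R,4R)-4-bromo-2-(hydroxymethyl)-1,3,3-trimethyl-2-(prop-2-en-1-yl)cyclohexan-1-ol
Product: 15 (1S,3R,6R)-3-bromo-6-hydroxy-2,2,6-trimethyl-1-(prop-2-en-1-yl)cyclohexane-1-carbaldehyde
Conditions: Dess–Martin periodinane, CH2Cl2, 0 → 23 °C
Reagents that add atoms: none
Why: Dess–Martin oxidation converts only the primary alcohol (the tertiary one cannot be oxidised) into an aldehyde that has no α-hydrogen and is kept non-basic to avoid retro-aldol cleavage.

Step 11
Reactants: 15 (1S,3R,6R)-3-bromo-6-hydroxy-2,2,6-trimethyl-1-(prop-2-en-1-yl)cyclohexane-1-carbaldehyde; 16 2-methylallylmagnesium chloride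
Product: 17 (1R,2R,4R)-4-bromo-2-[(1RS)-1-hydroxy-3-methylbut-3-en-1-yl]-1,3,3-trimethyl-2-(prop-2-en-1-yl)cyclohexan-1-ol
Conditions: THF, −78 °C (3 equiv of 16); then H2O
Reagents that add atoms: none
Why: Grignard 1,2-addition through the compact six-membered allyl-transfer transition state reaches the neopentyl aldehyde at −78 °C (one equivalent is consumed by the hydroxyl), and the C5 configuration is irrelevant because it is erased in step 13.

Step 12
Reactants: 17 (1R,2R,4R)-4-bromo-2-[(1RS)-1-hydroxy-3-methylbut-3-en-1-yl]-1,3,3-trimethyl-2-(prop-2-en-1-yl)cyclohexan-1-ol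
Product: 18 (5RS,6R,7R,10R)-10-bromo-3,7,11,11-tetramethylspiro[5.5]undec-2-ene-5,7-diol
Conditions: second-generation Grubbs catalyst (5 mol %), CH2Cl2, 40 °C
Reagents that add atoms: none
Why: Ring-closing metathesis of a monosubstituted and a 1,1-disubstituted alkene closes ring B as the trisubstituted C2=C3 cyclohexene, helped by the gem-disubstitution at the spiro carbon.

Step 13
Reactants: 18 (5RS,6R,7R,10R)-10-bromo-3,7,11,11-tetramethylspiro[5.5]undec-2-ene-5,7-diol
Product: 19 (6S,7R,10R)-10-bromo-7-hydroxy-3,7,11,11-tetramethylspiro[5.5]undec-2-en-5-one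
Conditions: Dess–Martin periodinane, CH2Cl2, 0 → 23 °C
Reagents that add atoms: none
Why: Dess–Martin oxidation of the secondary alcohol under non-basic conditions gives the β-hydroxy ketone without conjugating the β,γ-alkene or triggering retro-aldol cleavage.

Step 14
Reactants: 19 (6S,7R,10R)-10-bromo-7-hydroxy-3,7,11,11-tetramethylspiro[5.5]undec-2-en-5-one
Product: 20 (5S,6R,7R,10R)-10-bromo-3,7,11,11-tetramethylspiro[5.5]undec-2-ene-5,7-diol
Conditions: Me4NBH(OAc)3, MeCN/AcOH (1:1), −30 → 0 °C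
Reagents that add atoms: none
Why: Saksena–Evans hydroxyl-directed reduction, in which hydride is delivered intramolecularly from the boron bound to the C7 oxygen onto the ketone face on which C7 sits (also the face anti to the CMe2 carbon C11), giving the 5S alcohol (anti 1,3-diol).

Step 15
Reactants: 20 (5S,6R,7R,10R)-10-bromo-3,7,11,11-tetramethylspiro[5.5]undec-2-ene-5,7-diol
Product: 21 (5S,6R,7R,10R)-10-bromo-5,7-O-(di-tert-butylsilanediyl)-3,7,11,11-tetramethylspiro[5.5]undec-2-ene-5,7-diol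
Conditions: t-Bu2Si(OTf)2, 2,6-lutidine, CH2Cl2, 0 → 23 °C
Reagents that add atoms: di-tert-butylsilyl bis(trifluoromethanesulfonate), CC(C)(C)[Si](OS(=O)(=O)C(F)(F)F)(OS(=O)(=O)C(F)(F)F)C(C)(C)C
Why: Silylene acetal formation ties O5 and O7 into a six-membered ring, which is only possible with C5–O and C6–C7 both equatorial on ring B and therefore locks C11 axial while masking both hydroxyls against haloetherification.

Step 16
Reactants: 21 (5S,6R,7R,10R)-10-bromo-5,7-O-(di-tert-butylsilanediyl)-3,7,11,11-tetramethylspiro[5.5]undec-2-ene-5,7-diol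
Product: 22 (2R,3S,5S,6R,7R,10R)-10-bromo-5,7-O-(di-tert-butylsilanediyl)-2,3-epoxy-3,7,11,11-tetramethylspiro[5.5]undecane-5,7-diol
Conditions: mCPBA, CH2Cl2, 0 °C
Reagents that add atoms: 3-chloroperoxybenzoic acid, OOC(=O)c1cccc(Cl)c1
Why: Prilezhaev epoxidation takes place on the alkene face anti to the axial C11 (syn to the equatorial C7), as in α-face epoxidation of steroidal 2-enes, placing the oxirane oxygen on the face that chlorine will finally occupy at C3.

Step 17
Reactants: 22 (2R,3S,5S,6R,7R,10R)-10-bromo-5,7-O-(di-tert-butylsilanediyl)-2,3-epoxy-3,7,11,11-tetramethylspiro[5.5]undecane-5,7-diol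
Product: 23 (2S,3S,5S,6R,7R,10R)-2,10-dibromo-5,7-O-(di-tert-butylsilanediyl)-3,7,11,11-tetramethylspiro[5.5]undecane-3,5,7-triol
Conditions: 48% aq. HBr, CHCl3, 0 °C
Reagents that add atoms: hydrogen bromide, Br
Why: Fürst–Plattner trans-diaxial epoxide opening, in which bromide attacks C2 axially with inversion in the locked chair (as 5α,6α-epoxy steroids give 6β-bromo-5α-ols), setting C2 as S and leaving an axial tertiary alcohol at C3.

Step 18
Reactants: 23 (2S,3S,5S,6R,7R,10R)-2,10-dibromo-5,7-O-(di-tert-butylsilanediyl)-3,7,11,11-tetramethylspiro[5.5]undecane-3,5,7-triol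
Product: 25 (2S,3S,5S,6R,7R,10R)-2,10-dibromo-3-chloro-5,7-O-(di-tert-butylsilanediyl)-3,7,11,11-tetramethylspiro[5.5]undecane-5,7-diol, via bromonium chloride 24 (not isolated)
Conditions: HCl (4 M in dioxane), CH2Cl2, −20 → 0 °C
Reagents that add atoms: hydrogen chloride, Cl
Why: Tertiary alcohol to chloride with retention by neighbouring-group participation, in which the antiperiplanar axial C2 bromine expels the protonated hydroxyl to give bromonium ion 24 and chloride opens it at the tertiary carbon C3 on the face the hydroxyl left (Markovnikov and diaxial), setting C3 as S.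

Step 19
Reactants: 25 (2S,3S,5S,6R,7R,10R)-2,10-dibromo-3-chloro-5,7-O-(di-tert-butylsilanediyl)-3,7,11,11-tetramethylspiro[5.5]undecane-5,7-diol
Product: 26 (2S,3S,5S,6R,7R,10R)-2,10-dibromo-3-chloro-3,7,11,11-tetramethylspiro[5.5]undecane-5,7-diol (CNP0298877.1)
Conditions: HF·pyridine, pyridine, THF, 0 → 23 °C
Reagents that add atoms: none
Why: Fluoride-mediated cleavage of the di-tert-butylsilylene acetal under buffered, non-basic conditions frees the 5,7-diol, so neither the tertiary chloride nor the bromides can eliminate or be displaced by an alkoxide.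

## Compound list

1 | 3-methylbut-2-en-1-ol (prenol) | CC(C)=CCO | starting material
2 | (2R)-2-bromo-3-chloro-3-methylbutan-1-ol | OC[C@@H](Br)C(C)(C)Cl | intermediate
3 | (2R)-2-bromo-3-chloro-3-methylbutyl trifluoromethanesulfonate | O=S(=O)(OC[C@@H](Br)C(C)(C)Cl)C(F)(F)F | intermediate
4 | ethyl 2-acetylpent-4-enoate (ethyl 2-allylacetoacetate, racemic) | CCOC(=O)C(CC=C)C(C)=O | starting material
5 | sodium lithium dianion of 4 (not isolated) | [Na+].[Li+].[CH2-]C([O-])=C(CC=C)C(=O)OCC | intermediate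
6 | ethyl (6R)-6-bromo-7-chloro-7-methyl-3-oxo-2-(prop-2-en-1-yl)octanoate (C2 epimers) | CCOC(=O)C(CC=C)C(=O)CC[C@@H](Br)C(C)(C)Cl | intermediate
7 | ethyl (2E,6R)-6-bromo-7-chloro-7-methyl-3-[(4-methylbenzenesulfonyl)oxy]-2-(prop-2-en-1-yl)oct-2-enoate | CCOC(=O)/C(CC=C)=C(/OS(=O)(=O)c1ccc(C)cc1)CC[C@@H](Br)C(C)(C)Cl | intermediate
8 | ethyl (2Z,6R)-6-bromo-7-chloro-3,7-dimethyl-2-(prop-2-en-1-yl)oct-2-enoate | CCOC(=O)/C(CC=C)=C(/C)CC[C@@H](Br)C(C)(C)Cl | intermediate
9 | (2Z,6R)-6-bromo-7-chloro-3,7-dimethyl-2-(prop-2-en-1-yl)oct-2-en-1-ol | OC/C(CC=C)=C(/C)CC[C@@H](Br)C(C)(C)Cl | intermediate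
10 | tert-butyl (2Z,6R)-6-bromo-7-chloro-3,7-dimethyl-2-(prop-2-en-1-yl)oct-2-en-1-yl carbonate | CC(C)(C)OC(=O)OC/C(CC=C)=C(/C)CC[C@@H](Br)C(C)(C)Cl | intermediate
11 | bromonium chloride formed from 10 by loss of chloride (not isolated) | CC(C)(C)OC(=O)OC/C(CC=C)=C(/C)CC[C@@H]([Br+]1)C1(C)C.[Cl-] | intermediate
12 | 2-tert-butoxy-1,3-dioxan-2-ylium chloride fused to the new bromocyclohexane (not isolated) | CC1(C)[C@H](Br)CC[C@@]2(C)O[C+](OC(C)(C)C)OC[C@@]12CC=C.[Cl-] | intermediate
13 | (4aR,6R,8aR)-6-bromo-5,5,8a-trimethyl-4a-(prop-2-en-1-yl)hexahydro-4H-1,3-benzodioxin-2-one | CC1(C)[C@H](Br)CC[C@@]2(C)OC(=O)OC[C@@]12CC=C | intermediate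
14 | (1R,2R,4R)-4-bromo-2-(hydroxymethyl)-1,3,3-trimethyl-2-(prop-2-en-1-yl)cyclohexan-1-ol | CC1(C)[C@H](Br)CC[C@@](C)(O)[C@]1(CO)CC=C | intermediate
15 | (1S,3R,6R)-3-bromo-6-hydroxy-2,2,6-trimethyl-1-(prop-2-en-1-yl)cyclohexane-1-carbaldehyde | CC1(C)[C@H](Br)CC[C@@](C)(O)[C@]1(C=O)CC=C | intermediate
16 | 2-methylallylmagnesium chloride | C=C(C)C[Mg]Cl | starting material
17 | (1R,2R,4R)-4-bromo-2-[(1RS)-1-hydroxy-3-methylbut-3-en-1-yl]-1,3,3-trimethyl-2-(prop-2-en-1-yl)cyclohexan-1-ol | CC1(C)[C@H](Br)CC[C@@](C)(O)[C@]1(C(O)CC(C)=C)CC=C | intermediate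
18 | (5RS,6R,7R,10R)-10-bromo-3,7,11,11-tetramethylspiro[5.5]undec-2-ene-5,7-diol | CC1(C)[C@H](Br)CC[C@@](C)(O)[C@]12CC=C(C)CC2O | intermediate
19 | (6S,7R,10R)-10-bromo-7-hydroxy-3,7,11,11-tetramethylspiro[5.5]undec-2-en-5-one | CC1(C)[C@H](Br)CC[C@@](C)(O)[C@]12CC=C(C)CC2=O | intermediate
20 | (5S,6R,7R,10R)-10-bromo-3,7,11,11-tetramethylspiro[5.5]undec-2-ene-5,7-diol | CC1(C)[C@H](Br)CC[C@@](C)(O)[C@]12CC=C(C)C[C@@H]2O | intermediate
21 | (5S,6R,7R,10R)-10-bromo-5,7-O-(di-tert-butylsilanediyl)-3,7,11,11-tetramethylspiro[5.5]undec-2-ene-5,7-diol | CC1(C)[C@H](Br)CC[C@@]2(C)O[Si](C(C)(C)C)(C(C)(C)C)O[C@H]3CC(C)=CC[C@]123 | intermediate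
22 | (2R,3S,5S,6R,7R,10R)-10-bromo-5,7-O-(di-tert-butylsilanediyl)-2,3-epoxy-3,7,11,11-tetramethylspiro[5.5]undecane-5,7-diol | CC1(C)[C@H](Br)CC[C@@]2(C)O[Si](C(C)(C)C)(C(C)(C)C)O[C@H]3C[C@]4(C)O[C@@H]4C[C@]123 | intermediate
23 | (2S,3S,5S,6R,7R,10R)-2,10-dibromo-5,7-O-(di-tert-butylsilanediyl)-3,7,11,11-tetramethylspiro[5.5]undecane-3,5,7-triol | CC1(C)[C@H](Br)CC[C@@]2(C)O[Si](C(C)(C)C)(C(C)(C)C)O[C@H]3C[C@](C)(O)[C@@H](Br)C[C@]123 | intermediate
24 | C2–C3 bromonium chloride formed from 23 by loss of water (not isolated) | CC1(C)[C@H](Br)CC[C@@]2(C)O[Si](C(C)(C)C)(C(C)(C)C)O[C@H]3C[C@@]4(C)[Br+][C@H]4C[C@]123.[Cl-] | intermediate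
25 | (2S,3S,5S,6R,7R,10R)-2,10-dibromo-3-chloro-5,7-O-(di-tert-butylsilanediyl)-3,7,11,11-tetramethylspiro[5.5]undecane-5,7-diol | CC1(C)[C@H](Br)CC[C@@]2(C)O[Si](C(C)(C)C)(C(C)(C)C)O[C@H]3C[C@](C)(Cl)[C@@H](Br)C[C@]123 | intermediate
26 | (2S,3S,5S,6R,7R,10R)-2,10-dibromo-3-chloro-3,7,11,11-tetramethylspiro[5.5]undecane-5,7-diol | CC1(C)[C@H](Br)CC[C@@](C)(O)[C@]12C[C@H](Br)[C@@](C)(Cl)C[C@@H]2O | target

## Step count and risk

Total step count: 19. Longest linear sequence: 19 steps (1 → 26); compounds 4 and 16 are bought.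

The three steps most likely to fail:

**Step 8 (spiro-precursor cyclisation).** The chair closure of a (Z)-alkene onto a tertiary centre next to a carbon that becomes quaternary may lose out to elimination. The fallback inverts the order of ring formation, so that ring A is closed onto a preformed ring B (the γ-bisabolene-to-chamigrene closure). It sets out from allylic alcohol 9 and comes back at 18.
- MnO2 in CH2Cl2 gives (2Z,6R)-6-bromo-7-chloro-3,7-dimethyl-2-(prop-2-en-1-yl)oct-2-enal F4.
- Reagent-controlled methallylboration with B-(2-methylallyl)diisopinocampheylborane gives (4R,5Z,9R)-9-bromo-10-chloro-2,6,10-trimethyl-5-(prop-2-en-1-yl)undeca-1,5-dien-4-ol F5. The antipode is chosen for the 4R carbinol, which places the carbonate on the face opposite to C11 in the chair closure.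
- Ring-closing metathesis with second-generation Grubbs catalyst gives (1R,2Z)-2-[(5R)-5-bromo-6-chloro-6-methylheptan-2-ylidene]-5-methylcyclohex-4-en-1-ol F6.
- Boc2O/DMAP gives tert-butyl (1R,2Z)-2-[(5R)-5-bromo-6-chloro-6-methylheptan-2-ylidene]-5-methylcyclohex-4-en-1-yl carbonate F7.
- HFIP with 2,6-di-tert-butyl-4-methylpyridine closes ring A onto the exocyclic alkene to give (5R,6R,7R,10R)-10-bromo-3,7,11,11-tetramethylspiro[5.5]undec-2-ene-5,7-diyl carbonate F8.
- K2CO3/MeOH gives the (5R)-epimer of diol 18, where the route is rejoined; C5 is reset in steps 13 and 14.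

**Step 4 (alkene geometry).** The (E)-enol tosylation of an α-allyl β-ketoester may not be clean, and the Negishi step could erode geometry. The fallback makes the tetrasubstituted alkene by syn-carbocupration instead. It sets out from triflate 3 and comes back at 8, bypassing steps 3 to 5.
- Alkylation of 3 with 3-lithio-1-(trimethylsilyl)prop-1-yne (THF, −78 °C) gives [(5R)-5-bromo-6-chloro-6-methylhept-1-yn-1-yl]trimethylsilane F1.
- K2CO3/MeOH removes silicon to give (5R)-5-bromo-6-chloro-6-methylhept-1-yne F2.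
- LiN(SiMe3)2 then ethyl chloroformate at −78 °C gives ethyl (6R)-6-bromo-7-chloro-7-methyloct-2-ynoate F3.
- Me2CuLi at −78 °C adds methyl and copper syn, and trapping the alkenylcuprate with allyl bromide puts methyl cis to allyl and the chain cis to the ester, which is enoate 8.

**Step 17 (regiochemistry of epoxide opening).** Acid may open the trisubstituted epoxide at the tertiary carbon, or the silylene may not survive HBr. The fallback sets C2–Br by SN2 opening of a cyclic sulfate. It sets out from alkene 21 and comes back at 23.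
- OsO4 (cat.)/NMO dihydroxylates the same open face to give (2R,3S,5S,6R,7R,10R)-10-bromo-5,7-O-(di-tert-butylsilanediyl)-3,7,11,11-tetramethylspiro[5.5]undecane-2,3,5,7-tetrol F9.
- SOCl2/Et3N, then RuCl3 (cat.)/NaIO4, gives (2R,3S,5S,6R,7R,10R)-10-bromo-5,7-O-(di-tert-butylsilanediyl)-3,7,11,11-tetramethylspiro[5.5]undecane-2,3,5,7-tetrol 2,3-cyclic sulfate F10.
- LiBr in THF attacks the secondary carbon C2 axially with inversion, and mild acidic hydrolysis (cat. H2SO4, THF/H2O) of the tertiary sulfate monoester gives bromohydrin 23.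

## Further compounds

F1 | step 4 | [(5R)-5-bromo-6-chloro-6-methylhept-1-yn-1-yl]trimethylsilane | C[Si](C)(C)C#CCC[C@@H](Br)C(C)(C)Cl
F2 | step 4 | (5R)-5-bromo-6-chloro-6-methylhept-1-yne | C#CCC[C@@H](Br)C(C)(C)Cl
F3 | step 4 | ethyl (6R)-6-bromo-7-chloro-7-methyloct-2-ynoate | CCOC(=O)C#CCC[C@@H](Br)C(C)(C)Cl
F4 | step 8 | (2Z,6R)-6-bromo-7-chloro-3,7-dimethyl-2-(prop-2-en-1-yl)oct-2-enal | O=C/C(CC=C)=C(/C)CC[C@@H](Br)C(C)(C)Cl
F5 | step 8 | (4R,5Z,9R)-9-bromo-10-chloro-2,6,10-trimethyl-5-(prop-2-en-1-yl)undeca-1,5-dien-4-ol | C=C(C)C[C@@H](O)/C(CC=C)=C(/C)CC[C@@H](Br)C(C)(C)Cl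
F6 | step 8 | (1R,2Z)-2-[(5R)-5-bromo-6-chloro-6-methylheptan-2-ylidene]-5-methylcyclohex-4-en-1-ol | O[C@@H]1CC(C)=CC/C1=C(\C)CC[C@@H](Br)C(C)(C)Cl
F7 | step 8 | tert-butyl (1R,2Z)-2-[(5R)-5-bromo-6-chloro-6-methylheptan-2-ylidene]-5-methylcyclohex-4-en-1-yl carbonate | CC(C)(C)OC(=O)O[C@@H]1CC(C)=CC/C1=C(\C)CC[C@@H](Br)C(C)(C)Cl
F8 | step 8 | (5R,6R,7R,10R)-10-bromo-3,7,11,11-tetramethylspiro[5.5]undec-2-ene-5,7-diyl carbonate | CC1(C)[C@H](Br)CC[C@@]2(C)OC(=O)O[C@@H]3CC(C)=CC[C@]123
F9 | step 17 | (2R,3S,5S,6R,7R,10R)-10-bromo-5,7-O-(di-tert-butylsilanediyl)-3,7,11,11-tetramethylspiro[5.5]undecane-2,3,5,7-tetrol | CC1(C)[C@H](Br)CC[C@@]2(C)O[Si](C(C)(C)C)(C(C)(C)C)O[C@H]3C[C@](C)(O)[C@H](O)C[C@]123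
F10 | step 17 | (2R,3S,5S,6R,7R,10R)-10-bromo-5,7-O-(di-tert-butylsilanediyl)-3,7,11,11-tetramethylspiro[5.5]undecane-2,3,5,7-tetrol 2,3-cyclic sulfate | CC1(C)[C@H](Br)CC[C@@]2(C)O[Si](C(C)(C)C)(C(C)(C)C)O[C@H]3C[C@]4(C)OS(=O)(=O)O[C@@H]4C[C@]123
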